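Its constants are assumed.

- Elm was larch's neighbour: the same charge at the same 25 °C until 8.0 s, then −25 °C, while alder stood cold throughout and ash stood at 0 °C.

the same everywhere: substrate 20 mM; free catalyst 28 µM; time 25 s
- alder: temperature −25 °C
- elm: at 25 °C until 8.0 s, from then on at −25 °C
- larch: temperature 25 °C
- ash: temperature 0 °C

    substrate + free catalyst ⇌ catalyst intermediate A (K1 = 5.48 M⁻¹, k1 = 8510 M⁻¹ s⁻¹, Ea1 = 14.0 kJ mol⁻¹, ΔH1 = −38.0 kJ mol⁻¹)
    catalyst intermediate A → catalyst intermediate B (k2 = 134 s⁻¹, Ea2 = 52.0 kJ mol⁻¹)
    catalyst intermediate B → free catalyst + product (k3 = 121 s⁻¹, Ea3 = 68.0 kJ mol⁻¹)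
    2 catalyst intermediate B ⇌ resting dimer, settled at all times (K4 = 4.80 × 10⁶ M⁻¹, ΔH4 = −24.0 kJ mol⁻¹)
    (constants at 25 °C)

- a species is counted by the substrate in it: one resting dimer counts as two
- two of one species on the left: rate k times its square, two consumed each time
- the constants hold at 25 °C; other temperatures follow from the activation energies and enthalpies

* the best flask by amount of product, in percent of the substrate charged; "all alike" if 1.5 percentage points covers them all (alder / elm / larch / ash / all alike)
* amount of product at the end, in percent of the substrate charged, alder
* amount of product at the end, in percent of the substrate charged, elm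
* amount of product at the end, in percent of the substrate charged, larch
* amount of product at the end, in percent of the substrate charged, ash

- I began with a ladder of rates for larch, fastest first: catalyst intermediate A falls back at 1550 s⁻¹, free catalyst takes up substrate at 170 s⁻¹, and the second and third steps run at 134 s⁻¹ and 121 s⁻¹.
- All of these take milliseconds, and the dimer is kept at balance, so I took the catalyst forms as steady shares. With X the concentration of catalyst intermediate B and S that of substrate, the flow is v, the third constant times X.
- Catalyst intermediate A then stands at v over the second constant, and free catalyst at A times the back rate plus that constant, over the uptake rate. The dimer stands at its constant times X squared, counted twice.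
- Adding these forms to equal the charge gave a quadratic in X whose linear coefficient was 10.9 at full substrate, so X was 1.23 µM and v was 0.149 mM s⁻¹. I carried this working rate, the third constant times the steady amount of catalyst intermediate B.
- The next rung was the time for that flow to pass the whole catalyst charge once, about 0.188 s. The lowest rung was the substrate, which v would use up in 134 s, longer than the 25 s run.
- The curve of S was therefore gentle, and I replaced it by its mean. For larch, S was 18.1 mM, v was 0.145 mM s⁻¹, and the product was 18.2%.
- To check that step, I reckoned v at the end substrate, 16.4 mM, which gave 0.141 mM s⁻¹. Averaging the two end rates gave larch 18.1%, so the mean cost 0.028 percentage points.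
- For elm's warm stretch, the mean S of 19.4 mM gave 0.148 mM s⁻¹ and 5.92%.
- For the cold I supposed the charge sat as resting dimer, with its constant at 3.38 × 10⁷ M⁻¹ and the third constant lower by a factor of 250. That gave v of 3.10 × 10⁻⁴ mM s⁻¹, slower than warm elm.
- By this reckoning alder came to 0.0387%, and elm's cold stretch added 0.0263%, hardly any beside its warm stretch, for a total of 5.95%. I did not reckon ash.
- The forecast named larch, with alder 0.037%, elm 5.9%, larch 18% and ash 1.25%, on the grounds that cooling “pushes more catalyst into the resting dimer”.
- The run gave larch as best, with alder 0.0374%, elm 5.92%, larch 18.1% and ash 1.27%.
- The neighbour of elm held 0.070 mM of free catalyst, 2.50 times elm's charge of it. The same reckoning started at v of 0.265 mM s⁻¹, 1.78 times elm's 0.149 mM s⁻¹, and its mean substrate of 18.9 mM gave 0.263 mM s⁻¹. With the cold stretch scaled by the square root of the charge, that made 10.6%. The neighbour flask gave 10.5% at 25.0 s, with the resting dimer, the resting state, holding 98.0% of the catalyst.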